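Readings and results were computed on assumed constants; the scatter is artificial.

Amounts first: D is charged as a fixed 0.2 mol% of J, so [D] rises with [J], and a rate first order in each, all else held, converts a larger fraction the fuller the flask.

| setting | beta | gamma | flask |
|---|---|---|---|
| J | 1.1 M | 1.7 M | 0.77 M |
| Q | 69 mM (held) | 69 mM (held) | 69 mM (held) |
| D | 0.2 mol% | 0.2 mol% | 0.2 mol% |
| remark | run made earlier | run made earlier |  |
| time |  |  | 2.5 d |

| run | time / d | L / % | G / % |
|---|---|---|---|
| beta | 0.167 | 10.2 | 0 |
| beta | 0.500 | 25.9 | 0.2 |
| beta | 0.833 | 43.7 | 1.2 |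
| beta | 1.25 | 56.8 | 0.4 |
| beta | 2.08 | 77.3 | 2.1 |
| beta | 2.50 | 84.8 | 0.2 |
| gamma | 0.208 | 10.5 | 0.3 |
| gamma | 0.333 | 14.0 | 0 |
| gamma | 0.500 | 23.7 | 1.6 |
| gamma | 0.833 | 36.5 | 1.0 |
| gamma | 1.67 | 64.6 | 0.8 |
| gamma | 2.50 | 81.1 | 0.1 |

(standard deviation of a reading: 1 percentage point)

- amount of L and G together at 2.5 d, in percent of the J charged
- the change that raises the amount of L and G together at 2.5 d, in percent of the J charged most ("none" if none brings more than 2 percentage points) (autumn / spring / summer / none)
- amount of L and G together at 2.5 d, in percent of the J charged, after summer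

- autumn: doubling the saturation concentration of Q, all else as stated
- spring: doubling the transfer coefficient of Q, all else as stated
- summer: doubling the amount of D, all else as stated

- amounts and yields of L count G too
- at the start none of Q is in solution

The last rows of the two tables, both at 2.50 d, show the opposite. Beta stands at 84.8% and gamma at 81.1%. As logarithms of charged over left these are 1.88 and 1.67, so gamma, with 1.55 times the [D] charged, has come less far.

Suppose Q in solution is fed at a capped rate W and acts at first order. Integrating the rate with the two resistances in series gives a time bill: t = [J]x/W + ln(charged/left)/k. Here [J] is the starting value, x the fraction converted, and k the pseudo-first-order constant, taken as proportional to the [D] charged.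

The two rows give W = 0.790 M d⁻¹ and, for beta, k = 1.43 d⁻¹. Both are readings that carry the scatter of those two rows. The asked flask, with less [D] charged, has k = 1.00 d⁻¹.

Rearranged as left = exp(−k(t − [J]x/W)) and iterated from beta's fraction, the bill gives 81.9% for the flask. Of its 2.5 d, the transfer part takes 0.798 d and the reaction part 1.70 d, the larger.

Summer doubles k and gives 95.6%. Spring doubles W and gives 87.8%. Autumn doubles both and gives 98.3%, the highest.

The forecast says 83%, autumn, and 95% after summer, against the 81.9% and 95.6% reckoned here: “Autumn wins, narrowly over summer.”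

The flask gives 81.5%, autumn adds 15 percentage points against 13 points for summer, and summer reaches 94.5%.

    J + Z + D → D + L (k = 532 L² mol⁻² h⁻¹)
    Q ⇌ Z, rate k2*(csat - [Z]) (kL = 0.636 h⁻¹)
    D + L ⇌ G (K = 1.25 L mol⁻¹, k = 0.935 L mol⁻¹ h⁻¹)

In the flask at 2.50 d, G holds 43.8% of the catalyst charged and D 56.2%. Billed at 81.5% with its k of 1.00 d⁻¹, the flask costs 2.48 d of its 2.5 d. The neighbour flask with 0.12 mol% of D ran for the same 2.5 d, has k = 0.600 d⁻¹ and the same W, and its 68.3% costs 2.58 d.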